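The runs are calculated for substances that don't exist; noise was put on by code.

If maple's highest reading, 61.5 %, stood below cedar's, 64.5 %, then more charge cost target: that was your hunch, and you asked me for a quick number.

all flasks: gas phase 28 mM (held)
- cedar: substrate 0.12 M; run made earlier
- maple: substrate 0.50 M; run made earlier
- flask: substrate 0.25 M; time 3.0 d

| run | time / d | target / % | substrate / % |
|---|---|---|---|
| cedar | 0.104 | 36.9 | 61.9 |
| cedar | 0.208 | 59.1 | 33.0 |
| cedar | 0.417 | 64.5 | 8.4 |
| cedar | 0.833 | 36.7 | 1.9 |
| cedar | 1.67 | 9.1 | 0.4 |
| cedar | 3.00 | 0.7 | 0.5 |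
| maple | 0.104 | 18.2 | 81.9 |
| maple | 0.208 | 33.2 | 65.2 |
| maple | 0.417 | 56.2 | 37.1 |
| maple | 0.833 | 61.5 | 8.3 |
| maple | 1.67 | 22.3 | 0.8 |
| maple | 3.00 | 2.8 | 0.6 |

(scatter of a reading: 0.5 percentage points)

- the numbers in the tables scatter with a standard deviation of 0.5 percentage points
- at the start none of the gas phase is in solution

- when, up to 3.0 d, the flask holds most target
- the amount of target, in percent of the substrate charged, at that time

1. I took a stretch of each run and asked what fraction of the lost substrate had not appeared as target. Multiplying that fraction by [substrate]/[target] gave 0.229 for cedar and 0.208 for maple.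
2. I carried their mean, 0.218, as the over-reaction ratio (a selectivity factor): target's fractional loss rate divided by substrate's. Time dropped out of this division, and I assumed the charge did too.
3. On that assumption, the peak lay at [target]/[substrate] = 4.59. Integrating put that peak at substrate 14.3 % and target 65.4 %. Cedar's and maple's highest readings had substrate at 8.4 % and 8.3 %, less than 14.3 %, so I read both as past the peak.
4. Interpolating between readings, I put cedar at 14.3 % substrate near 0.336 d and maple near 0.682 d. A straight line in charge gave the flask 0.454 d, and I committed to that time with 65.4 %.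
5. The forecast differed from mine, later and lower, at 0.52 d and 63 %: “The peak comes when substrate feed equals target loss”.
6. The flask gave 0.447 d and 65.9 %.

    dissolved gas + target → over-reacted product (k = 7.74 × 10⁻⁴ M⁻¹ s⁻¹)
    gas phase ⇌ dissolved gas, rate k2*(csat - [dissolved gas]) (kL = 4.85 × 10⁻⁴ s⁻¹)
    substrate + dissolved gas ⇌ target (K = 1510 M⁻¹, k = 0.00403 M⁻¹ s⁻¹)

7. At its best time, 0.447 d, the flask stood at [target]/[substrate] = 4.37, where my ratio 0.218 had put the peak at 4.59. At 0.411 d the step from dissolved gas + target to over-reacted product gave target a half-life of 0.60 d, shorter than the 3.0 d allowed, and at 3.00 d the flask held 1.16 % target and 98.8 % over-reacted product.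
8. For the neighbour flask with 1.0 M substrate, the ratio 0.218 gave a best of 65.4 % again. The simulation gave 64.0 %.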